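The dihydrobenzofuran that carries the 4-hydroxyphenyl group (ring A) is cut at its aryl C7a–O1 bond and its C2–C3 bond, so that O1–C2 comes from 4-methoxybenzaldehyde. The key step is a one-pot [3+2] annulation that exploits the acidity of the doubly benzylic CH2 (future C3) between the central ring and the 3,5-dimethoxyphenyl ring: its carbanion adds to the aldehyde and the alkoxide displaces the ortho fluoride of the central ring. The precursor is a simple 2-bromo-6-fluoro-diarylmethane. A Heck reaction and an acid-induced cation–arene closure then build the seven-membered ring under control of C3, and ring B is added last by an o-quinone methide/chiral sulfonium ylide [4+1] annulation that also sorts the enantiomers.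

Key step: step 3

Remarks on the chemistry:
- Labels: O1, C2, C3, C3a and C7a are the atoms of ring A; ring B is the second dihydrobenzofuran; the central ring carries both furan oxygens.
- Assumption: the target has the 2,4-dihydroxyphenyl group of the seven-membered ring cis to H-3, the arrangement of the ampelopsin B family; the cation–arene closure of step 5 is taken to deliver it under control of C3.
- Compounds 8, 9, 11, 12, 13, 14 and 19 are racemic and are drawn as the enantiomer that leads to 21; the two enantiomers are separated as diastereomers in step 9.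
- Assumption: the (1R,4R,5R) antipode of sulfide 15 is taken to give the (2S,3S) ring B; if the sense proves opposite, its mirror image is used.

Step 1
Reactants: 1 3-bromo-5-fluorophenol
Product: 3 1-bromo-3-fluoro-2-iodo-5-(methoxymethoxy)benzene, via 3-bromo-5-fluoro-4-iodophenol 2 (not isolated)
Conditions: NIS, TsOH·H2O (cat.), MeCN, 0 °C; then i-Pr2NEt, MOMCl, 0 to 25 °C
Reagents that add atoms: N-iodosuccinimide, O=C1CCC(=O)N1I; chloromethyl methyl ether, COCCl
Why: Electrophilic aromatic iodination should go para to the phenol OH (the carbon between Br and F), and the phenol is then capped as its MOM ether (Williamson-type O-alkylation) so that the ring oxygen stays neutral in the later SNAr step.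

Step 2
Reactants: 3 1-bromo-3-fluoro-2-iodo-5-(methoxymethoxy)benzene; 4 1-(chloromethyl)-3,5-dimethoxybenzene
Product: 6 1-bromo-2-(3,5-dimethoxybenzyl)-3-fluoro-5-(methoxymethoxy)benzene, via (3,5-dimethoxybenzyl)zinc chloride 5 (not isolated)
Conditions: 4, Zn dust, LiCl, THF, 25 °C; then 3, Pd(PPh3)4 (5 mol %), THF, 50 °C
Reagents that add atoms: none
Why: Zinc inserts into the benzylic chloride and the benzylzinc reagent couples at the C–I bond (Negishi coupling), which undergoes oxidative addition much faster than the C–Br bond.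

Step 3
Reactants: 6 1-bromo-2-(3,5-dimethoxybenzyl)-3-fluoro-5-(methoxymethoxy)benzene; 7 4-methoxybenzaldehyde
Product: 9 rac-(2R,3R)-4-bromo-3-(3,5-dimethoxyphenyl)-6-(methoxymethoxy)-2-(4-methoxyphenyl)-2,3-dihydro-1-benzofuran, via carbinol adduct 8 (not isolated)
Conditions: KH (1.05 equiv), 18-crown-6, THF, 25 °C; then 7, −78 °C; then 60 °C
Reagents that add atoms: none
Why: Proposed new method: KH/18-crown-6 removes a proton from the doubly benzylic CH2 of 6 (the only C–H acid in reach, further acidified by the ortho F and Br), the potassium carbanion adds to the non-enolisable aldehyde 7 to give the alkoxide of 8 (C2–C3 bond), and on warming the crown-separated alkoxide displaces the ortho fluoride of the central ring by intramolecular addition–elimination (O1–C7a bond); the closest known reaction types are the one-pot benzylic deprotonation/addition/SNAr annulation of 2-fluorotoluenes with nitriles to indoles and the alkoxide SNAr cyclisation of 2-(2-fluorophenyl)ethanols to dihydrobenzofurans. The furan ring closes in a 5-exo mode at the C–F carbon. C2 and C3 should form as the racemic trans pair because the aldehyde addition is reversible at 60 °C and the ring-closing transition state that keeps the two aryl groups anti is the lower one; any cis isomer can still equilibrate at C2 under the acid of step 5. The step needs displacement of F and not Br, deprotonation at the CH2 only and a ring that is not deactivated: addition–elimination at C–F is far faster than at C–Br, no base strong enough to make an aryne remains once the carbanion is formed, and the MOM ether keeps the ring oxygen neutral.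

Step 4
Reactants: 9 rac-(2R,3R)-4-bromo-3-(3,5-dimethoxyphenyl)-6-(methoxymethoxy)-2-(4-methoxyphenyl)-2,3-dihydro-1-benzofuran; 10 1-ethenyl-2,4-dimethoxybenzene
Product: 11 rac-(2R,3R)-3-(3,5-dimethoxyphenyl)-4-[(E)-2-(2,4-dimethoxyphenyl)ethenyl]-6-(methoxymethoxy)-2-(4-methoxyphenyl)-2,3-dihydro-1-benzofuran
Conditions: Pd(OAc)2 (5 mol %), P(o-tol)3 (10 mol %), Et3N, DMF, 100 °C
Reagents that add atoms: none
Why: Mizoroki–Heck coupling of the aryl bromide at the terminal carbon of the electron-rich styrene, followed by syn β-hydride elimination, should give the (E)-stilbene, and an amine base without carboxylate disfavours C–H arylation of the neighbouring aryl ring.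

Step 5
Reactants: 11 rac-(2R,3R)-3-(3,5-dimethoxyphenyl)-4-[(E)-2-(2,4-dimethoxyphenyl)ethenyl]-6-(methoxymethoxy)-2-(4-methoxyphenyl)-2,3-dihydro-1-benzofuran
Product: 12 rac-tetracyclic phenol (ring A fused to the dibenzocycloheptane; 2R 3R and R at the CH-aryl methine; free 6-OH)
Conditions: HCl (3 M in MeOH), CH2Cl2, 40 °C
Reagents that add atoms: none
Why: Protonation of the stilbene at the carbon next to the central ring gives a 2,4-dimethoxybenzyl cation that is captured by the ortho carbon of the neighbouring 3,5-dimethoxyphenyl ring (intramolecular Friedel–Crafts alkylation closing the seven-membered ring), the C3 stereocentre directing the attack so that the new aryl group ends cis to H-3, while the same acid in methanol removes the MOM group.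

Step 6
Reactants: 12 rac-tetracyclic phenol
Product: 13 rac-tetracyclic salicylaldehyde (CHO on the central ring between the OH and the ring CH2)
Conditions: MgCl2, Et3N, (CH2O)n, MeCN, 80 °C
Reagents that add atoms: formaldehyde (as paraformaldehyde), C=O
Why: Magnesium phenoxide-directed ortho-formylation (Casnati–Skattebøl) touches only the ring with the free OH and should go to the ortho carbon that is para to O1, since the carbon between the two oxygens is the less reactive one in resorcinol-type rings.

Step 7
Reactants: 13 rac-tetracyclic salicylaldehyde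
Product: 14 rac-tetracyclic aryl tert-butyl carbonate of 13
Conditions: Boc2O, DMAP (cat.), i-Pr2NEt, CH2Cl2, 0 to 25 °C
Reagents that add atoms: di-tert-butyl dicarbonate, CC(C)(C)OC(=O)OC(=O)OC(C)(C)C
Why: DMAP-catalysed acylation of the phenol installs the carbonate that later triggers o-quinone methide formation.

Step 8
Reactants: 15 (1R,4R,5R)-isothiocineole; 16 (2,4-dimethoxyphenyl)methanol
Product: 17 S-(2,4-dimethoxybenzyl)-(1R,4R,5R)-isothiocineolium tetrafluoroborate
Conditions: HBF4·OEt2, CH2Cl2, 0 °C
Reagents that add atoms: tetrafluoroboric acid, F[B-](F)(F)F.[H+]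
Why: Acid ionises the electron-rich benzylic alcohol and the sulfide traps the cation on its exposed exo face (SN1 S-alkylation), which should give a single sulfonium diastereomer.

Step 9
Reactants: 14 rac-tetracyclic aryl tert-butyl carbonate; 18 (3,5-dimethoxyphenyl)magnesium chloride; 17 S-(2,4-dimethoxybenzyl)-(1R,4R,5R)-isothiocineolium tetrafluoroborate
Product: 20 nonamethyl ether of the target, via o-quinone methide 19 (not isolated)
Conditions: 18 (1.05 equiv), THF, −78 °C; then ylide from 17 and LiN(SiMe3)2 (THF, −78 °C), −78 to 0 °C; chromatographic separation of the diastereomers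
Reagents that add atoms: none
Why: The Grignard reagent adds to the aldehyde, the Boc group migrates to the new alkoxide and is expelled to give o-quinone methide 19, and the sulfonium ylide adds to its exocyclic carbon and is displaced by the phenoxide (5-exo-tet) in a [4+1] annulation of the Corey–Chaykovsky type, in which the chiral sulfide fixes the attacked face of the ylide carbon (C2 of ring B, S), trans ring closure relays this to C3 of ring B (S), and the same reagent control on both enantiomers of 14 turns them into two diastereomers from which 20, with the (2R,3R) ring A, is isolated.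

Step 10
Reactants: 20 nonamethyl ether of the target
Product: 21 CNP0283541.1
Conditions: BBr3 (excess), CH2Cl2, −78 to 25 °C; then MeOH, H2O
Reagents that add atoms: none
Why: Boron tribromide demethylation cleaves all nine aryl methyl ethers, the carbon stereocentres carry no exchangeable hydrogen, and a benzylic C2–O bond that ionises can only re-close to the favoured trans ring.

Compound list
1 | 3-bromo-5-fluorophenol | Oc1cc(F)cc(Br)c1 | starting material
2 | 3-bromo-5-fluoro-4-iodophenol | Oc1cc(F)c(I)c(Br)c1 | intermediate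
3 | 1-bromo-3-fluoro-2-iodo-5-(methoxymethoxy)benzene | COCOc1cc(F)c(I)c(Br)c1 | intermediate
4 | 1-(chloromethyl)-3,5-dimethoxybenzene | COc1cc(CCl)cc(OC)c1 | starting material
5 | (3,5-dimethoxybenzyl)zinc chloride | COc1cc(C[Zn]Cl)cc(OC)c1 | intermediate
6 | 1-bromo-2-(3,5-dimethoxybenzyl)-3-fluoro-5-(methoxymethoxy)benzene | COCOc1cc(F)c(Cc2cc(OC)cc(OC)c2)c(Br)c1 | intermediate
7 | 4-methoxybenzaldehyde | COc1ccc(C=O)cc1 | starting material
8 | rac-(1R,2R)-2-[2-bromo-6-fluoro-4-(methoxymethoxy)phenyl]-2-(3,5-dimethoxyphenyl)-1-(4-methoxyphenyl)ethanol (potassium alkoxide in the flask) | COc1ccc(cc1)[C@@H]([C@H](c1cc(OC)cc(OC)c1)c1c(F)cc(OCOC)cc1Br)O | intermediate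
9 | rac-(2R,3R)-4-bromo-3-(3,5-dimethoxyphenyl)-6-(methoxymethoxy)-2-(4-methoxyphenyl)-2,3-dihydro-1-benzofuran | COc1ccc([C@@H]2Oc3cc(OCOC)cc(Br)c3[C@H]2c2cc(OC)cc(OC)c2)cc1 | intermediate
10 | 1-ethenyl-2,4-dimethoxybenzene | C=Cc1ccc(OC)cc1OC | starting material
11 | rac-(2R,3R)-3-(3,5-dimethoxyphenyl)-4-[(E)-2-(2,4-dimethoxyphenyl)ethenyl]-6-(methoxymethoxy)-2-(4-methoxyphenyl)-2,3-dihydro-1-benzofuran | COc1ccc([C@@H]2Oc3cc(OCOC)cc(/C=C/c4ccc(OC)cc4OC)c3[C@H]2c2cc(OC)cc(OC)c2)cc1 | intermediate
12 | rac-tetracyclic phenol: ring A fused to the dibenzocycloheptane, (2R,3R), R at the CH(2,4-dimethoxyphenyl) methine, free OH on the central ring | COc1ccc([C@@H]2Oc3cc(O)cc4c3[C@H]2c2cc(OC)cc(OC)c2[C@@H](c2ccc(OC)cc2OC)C4)cc1 | intermediate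
13 | rac-tetracyclic salicylaldehyde: 12 with CHO between the OH and the ring CH2 | COc1ccc([C@@H]2Oc3cc(O)c(C=O)c4c3[C@H]2c2cc(OC)cc(OC)c2[C@@H](c2ccc(OC)cc2OC)C4)cc1 | intermediate
14 | rac-aryl tert-butyl carbonate of 13 | COc1ccc([C@@H]2Oc3cc(OC(=O)OC(C)(C)C)c(C=O)c4c3[C@H]2c2cc(OC)cc(OC)c2[C@@H](c2ccc(OC)cc2OC)C4)cc1 | intermediate
15 | (1R,4R,5R)-isothiocineole, (1R,4R,5R)-4,7,7-trimethyl-6-thiabicyclo[3.2.1]octane | C[C@@H]1CC[C@@H]2C[C@H]1SC2(C)C | starting material
16 | (2,4-dimethoxyphenyl)methanol | COc1ccc(CO)c(OC)c1 | starting material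
17 | S-(2,4-dimethoxybenzyl)-(1R,4R,5R)-isothiocineolium tetrafluoroborate (benzyl on the exo face of sulfur) | C[C@@H]1CC[C@@H]2C[C@H]1[S@@+](Cc1ccc(OC)cc1OC)C2(C)C.F[B-](F)(F)F | intermediate
18 | (3,5-dimethoxyphenyl)magnesium chloride (THF solution) | COc1cc([Mg]Cl)cc(OC)c1 | starting material
19 | rac-o-quinone methide from 14 (central ring as 6-oxo-cyclohexadienylidene, exocyclic =CH(3,5-dimethoxyphenyl), aryl drawn syn to the carbonyl) | COc1ccc([C@@H]2OC3=CC(=O)/C(=C\c4cc(OC)cc(OC)c4)C4=C3[C@H]2c2cc(OC)cc(OC)c2[C@@H](c2ccc(OC)cc2OC)C4)cc1 | intermediate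
20 | nonamethyl ether of the target: ring A (2R,3R), CH-aryl methine R, ring B (2S,3S) | COc1ccc([C@@H]2Oc3cc4c(c5c3[C@H]2c2cc(OC)cc(OC)c2[C@@H](c2ccc(OC)cc2OC)C5)[C@H](c2cc(OC)cc(OC)c2)[C@@H](c2ccc(OC)cc2OC)O4)cc1 | intermediate
21 | CNP0283541.1 | Oc1ccc([C@@H]2Oc3cc4c(c5c3[C@H]2c2cc(O)cc(O)c2[C@@H](c2ccc(O)cc2O)C5)[C@H](c2cc(O)cc(O)c2)[C@@H](c2ccc(O)cc2O)O4)cc1 | target

Total steps: 10. Longest linear sequence: 9 (steps 1 to 7, 9 and 10; step 8 makes the ylide precursor).

Steps most likely to fail

Step 3 (proposed new method). The metalation with KH is heterogeneous and may be slow. The fluoroarene is not activated, so ring closure may lag behind retro-addition; the alkoxide could then transfer hydride to free aldehyde, and the resulting ketone would go on to a benzofuran. The product ring could also be opened by base at C3. Fallback, from 6 back to 9, with the two events separated and each a known reaction: the potassium carbanion of 6 (KH, 18-crown-6, THF) is added to 7 at −78 °C and quenched cold, which gives carbinol 8 together with rac-(1S,2R)-2-[2-bromo-6-fluoro-4-(methoxymethoxy)phenyl]-2-(3,5-dimethoxyphenyl)-1-(4-methoxyphenyl)ethanol F1. The isolated carbinols are then closed with NaH in DMF at 80 °C (alkoxide SNAr cyclisation) to 9 and rac-(2S,3R)-4-bromo-3-(3,5-dimethoxyphenyl)-6-(methoxymethoxy)-2-(4-methoxyphenyl)-2,3-dihydro-1-benzofuran F2, and the cis isomer is removed by chromatography.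

Step 9. The o-quinone methide may be consumed by a second Grignard addition or by oligomerisation before the ylide captures it. Ionisation of the very electron-rich benzylic sulfonium may erode reagent control, and the two diastereomers, which differ only in remote stereocentres, may be hard to separate. Fallback, from 13 back to 20, building ring B by a catalyst-controlled rhodium-carbene C–H insertion. Alkylation of 13 with 2,4-dimethoxybenzyl chloride (K2CO3, DMF) gives the O-(2,4-dimethoxybenzyl) ether of 13 F3. Addition of 18 gives the diaryl carbinol F4 (epimers at the new carbinol carbon), and Dess–Martin periodinane oxidises it to the diaryl ketone F5. Hydrazine (AcOH, EtOH, 80 °C) gives the hydrazone F6, and MnO2 oxidises it to the diaryldiazomethane F7. Rh2(S-PTAD)4, or its antipode as needed for the S configuration at C3 of ring B, then inserts the donor/donor carbene into the ArO–CH2Ar group in a 1,5 sense to give the cis-fused-ring-B isomer of 20 F8. Catalytic CF3CO2H epimerises C2 of ring B through the benzylic cation to the trans ring of 20. The diastereomers from the racemate are separated as in the main route.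

Step 10. The Lewis acid may ionise the benzylic C2–O bonds, above all in ring B with its 2,4-dioxygenated aryl group, which would lead to ring opening and capture of the cation by a neighbouring arene; cleavage of nine ethers may also stop short. Fallback, from 20 back to 21, without Lewis acid and with no new compound: nucleophilic demethylation with NaSEt in DMF at 140 °C (SN2 attack of thiolate at the methyl carbon), with partly methylated material resubmitted.

Further compounds
F1 | step 3 | rac-(1S,2R)-2-[2-bromo-6-fluoro-4-(methoxymethoxy)phenyl]-2-(3,5-dimethoxyphenyl)-1-(4-methoxyphenyl)ethanol | COc1ccc(cc1)[C@H]([C@H](c1cc(OC)cc(OC)c1)c1c(F)cc(OCOC)cc1Br)O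
F2 | step 3 | rac-(2S,3R)-4-bromo-3-(3,5-dimethoxyphenyl)-6-(methoxymethoxy)-2-(4-methoxyphenyl)-2,3-dihydro-1-benzofuran | COc1ccc([C@H]2Oc3cc(OCOC)cc(Br)c3[C@H]2c2cc(OC)cc(OC)c2)cc1
F3 | step 9 | O-(2,4-dimethoxybenzyl) ether of 13 | COc1ccc([C@@H]2Oc3cc(OCc5ccc(OC)cc5OC)c(C=O)c4c3[C@H]2c2cc(OC)cc(OC)c2[C@@H](c2ccc(OC)cc2OC)C4)cc1
F4 | step 9 | diaryl carbinol from F3 and 18 (one carbinol epimer drawn) | COc1ccc([C@@H]2Oc3cc(OCc5ccc(OC)cc5OC)c([C@H](O)c5cc(OC)cc(OC)c5)c4c3[C@H]2c2cc(OC)cc(OC)c2[C@@H](c2ccc(OC)cc2OC)C4)cc1
F5 | step 9 | diaryl ketone from F4 | COc1ccc([C@@H]2Oc3cc(OCc5ccc(OC)cc5OC)c(C(=O)c5cc(OC)cc(OC)c5)c4c3[C@H]2c2cc(OC)cc(OC)c2[C@@H](c2ccc(OC)cc2OC)C4)cc1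
F6 | step 9 | hydrazone of F5 (one C=N isomer drawn) | COc1ccc([C@@H]2Oc3cc(OCc5ccc(OC)cc5OC)c(/C(=N/N)c5cc(OC)cc(OC)c5)c4c3[C@H]2c2cc(OC)cc(OC)c2[C@@H](c2ccc(OC)cc2OC)C4)cc1
F7 | step 9 | diaryldiazomethane from F6 | COc1ccc([C@@H]2Oc3cc(OCc5ccc(OC)cc5OC)c(C(=[N+]=[N-])c5cc(OC)cc(OC)c5)c4c3[C@H]2c2cc(OC)cc(OC)c2[C@@H](c2ccc(OC)cc2OC)C4)cc1
F8 | step 9 | isomer of 20 with cis ring B, (2R,3S) | COc1ccc([C@@H]2Oc3cc4c(c5c3[C@H]2c2cc(OC)cc(OC)c2[C@@H](c2ccc(OC)cc2OC)C5)[C@H](c2cc(OC)cc(OC)c2)[C@H](c2ccc(OC)cc2OC)O4)cc1
F0 | step 10 | none | none
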